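The butyrolactone is opened so that C-2 and both of its oxygens leave as a single CO2-level carbon bridging C-3 and C-5. C-3 is homobenzylic to the 3,4-dimethoxyphenyl ring, so it can be the β-carbon of a styrene: a formate-derived CO2 radical anion adds there, and the resulting carboxylate displaces chloride at C-5 to close the ring, after which base equilibration sets the 3,4-trans relationship. One operation therefore installs the carbonyl carbon, the ring oxygen and the C-3 stereocentre. The precursor is an (R)-configured homoallylic chloride bearing both aryl groups, made in two steps by copper-catalysed asymmetric SN2' benzylation of (E)-1,4-dichlorobut-2-ene and cross-metathesis.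

Key step: step 3

Assumption: the sense of induction of the copper catalyst in step 1 is not taken from analogy. L* denotes a BINOL-based phosphoramidite with a bis[1-(2-methoxyphenyl)ethyl]amino group, used as whichever antipode gives (R)-4; this is to be assigned on a test run against material from the auxiliary-based fallback.

Step 1
Reactants: 1 3,4,5-trimethoxybenzyl chloride; 2 (E)-1,4-dichlorobut-2-ene
Product: 4 (R)-4-chloro-3-(3,4,5-trimethoxybenzyl)but-1-ene, via (3,4,5-trimethoxybenzyl)magnesium chloride 3 (not isolated)
Conditions: Mg, Et2O, 0 °C to rt; then added slowly to 2, CuTC (3 mol %), L* (3.3 mol %), CH2Cl2, −78 °C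
Reagents that add atoms: none
Why: Copper-catalysed asymmetric allylic alkylation (SN2') of a 1,4-dihalobut-2-ene with a Grignard reagent should deliver the benzyl group to C-2 of 2 with allylic transposition and loss of chloride, the chiral Cu–phosphoramidite complex setting the (R) stereocentre while the remaining primary chloride is inert at −78 °C.

Step 2
Reactants: 4 (R)-4-chloro-3-(3,4,5-trimethoxybenzyl)but-1-ene; 5 3,4-dimethoxystyrene
Product: 6 4-[(1E,3R)-4-chloro-3-(3,4,5-trimethoxybenzyl)but-1-en-1-yl]-1,2-dimethoxybenzene
Conditions: Hoveyda–Grubbs II (5 mol %), 5 (3 equiv), CH2Cl2, 40 °C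
Reagents that add atoms: none
Why: Olefin cross-metathesis between the allylically branched terminal alkene and an excess of the styrene is driven by loss of ethylene and does not touch the stereocentre; the E isomer is expected, and either alkene geometry serves step 3.

Step 3
Reactants: 6 4-[(1E,3R)-4-chloro-3-(3,4,5-trimethoxybenzyl)but-1-en-1-yl]-1,2-dimethoxybenzene
Product: 9 (3R,4R)-3-(3,4-dimethoxybenzyl)-4-(3,4,5-trimethoxybenzyl)dihydrofuran-2(3H)-one, via γ-chloro carboxylate 7 (not isolated), via cis-lactone 8 (not isolated)
Conditions: HCO2K (5 equiv), 4CzIPN (2 mol %), mesna (20 mol %), DMSO, 450 nm LEDs, rt; then 60 °C; then DBU (1 equiv), 80 °C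
Reagents that add atoms: potassium formate, [K+].[O-]C=O
Why: Thiyl-mediated hydrogen-atom abstraction from formate gives CO2•−, which should add to the alkene carbon remote from the 3,4-dimethoxyphenyl ring (the future C-3) because only that mode gives a benzylic radical, and hydrogen-atom transfer from the thiol then closes the chain; the closest known reaction type is the photocatalytic anti-Markovnikov hydrocarboxylation of styrenes with formate, here telescoped with carboxylate O-alkylation. On warming, the γ-chloro carboxylate 7 should close the five-membered lactone by 5-exo-tet SN2 at the primary CH2Cl carbon, which forms the ring O–CH2 bond. C-4 was set in step 1 and is untouched, since no bond to it is made or broken and it carries no acidic hydrogen. The new C-3 stereocentre forms without facial control in the radical addition and is then set thermodynamically: DBU equilibrates cis-lactone 8 through the lactone enolate to the trans (3R,4R) isomer, with C-4 as the controlling element. The step needs regioselectivity in the radical addition, secured by the aryl-conjugated alkene, and chemoselectivity for the alkene over the C–Cl bond, secured by a primary alkyl chloride that CO2•−, formate and neutral thiol should leave alone at room temperature.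

Compound list
1 | 3,4,5-trimethoxybenzyl chloride | COc1cc(CCl)cc(OC)c1OC | starting material
2 | (E)-1,4-dichlorobut-2-ene | ClC/C=C/CCl | starting material
3 | (3,4,5-trimethoxybenzyl)magnesium chloride | COc1cc(C[Mg]Cl)cc(OC)c1OC | intermediate
4 | (R)-4-chloro-3-(3,4,5-trimethoxybenzyl)but-1-ene | ClC[C@@H](C=C)Cc1cc(OC)c(OC)c(OC)c1 | intermediate
5 | 3,4-dimethoxystyrene | C=Cc1ccc(OC)c(OC)c1 | starting material
6 | 4-[(1E,3R)-4-chloro-3-(3,4,5-trimethoxybenzyl)but-1-en-1-yl]-1,2-dimethoxybenzene | ClC[C@@H](/C=C/c1ccc(OC)c(OC)c1)Cc1cc(OC)c(OC)c(OC)c1 | intermediate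
7 | potassium (2RS,3R)-4-chloro-2-(3,4-dimethoxybenzyl)-3-(3,4,5-trimethoxybenzyl)butanoate (both C-2 epimers) | [K+].[O-]C(=O)C(Cc1ccc(OC)c(OC)c1)[C@H](CCl)Cc1cc(OC)c(OC)c(OC)c1 | intermediate
8 | (3S,4R)-3-(3,4-dimethoxybenzyl)-4-(3,4,5-trimethoxybenzyl)dihydrofuran-2(3H)-one (cis-lactone) | COc1ccc(C[C@@H]2C(=O)OC[C@@H]2Cc2cc(OC)c(OC)c(OC)c2)cc1OC | intermediate
9 | (3R,4R)-3-(3,4-dimethoxybenzyl)-4-(3,4,5-trimethoxybenzyl)dihydrofuran-2(3H)-one | COc1ccc(C[C@H]2C(=O)OC[C@@H]2Cc2cc(OC)c(OC)c(OC)c2)cc1OC | target

Total step count: 3. Longest linear sequence: 3 steps (1 → 4 → 6 → 9).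

Steps most likely to fail

Step 3. CO2•− may add only slowly to the electron-rich, 1,2-disubstituted styrene, so that thiol–ene addition or consumption of the primary chloride by thiolate or formate competes; the base equilibration may also stall short of the trans isomer. The fallback sets out from 4 and comes back to the route at 9, building the lactone carbonyl from the vinyl group instead. Compound 4 is hydroborated (9-BBN, THF; then NaBO3·4H2O) to (R)-4-chloro-3-(3,4,5-trimethoxybenzyl)butan-1-ol F1. This is oxidised (TEMPO, PhI(OAc)2, MeCN/H2O) to (R)-4-chloro-3-(3,4,5-trimethoxybenzyl)butanoic acid F2. Cyclisation with Et3N in DMF at 60 °C should give (R)-4-(3,4,5-trimethoxybenzyl)dihydrofuran-2(3H)-one F3. Its lithium enolate (LiHMDS, THF, −78 °C) is alkylated with 3,4-dimethoxybenzyl bromide anti to the C-4 substituent, which should give 9 directly as the trans isomer.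

Step 1. Wurtz homocoupling may consume the electron-rich benzylic chloride during Grignard formation, and γ-selectivity or enantioinduction may drop when a benzylic rather than a simple alkyl group is transferred from copper. The fallback sets out from 1 and comes back to the route at 4, using auxiliary control. (R)-4-Benzyl-3-(but-3-enoyl)oxazolidin-2-one F4 is prepared from but-3-enoic acid and (R)-4-benzyloxazolidin-2-one (PivCl, Et3N, LiCl, THF). It is deprotonated with NaHMDS at −78 °C and alkylated with 1 (NaI activation) on the face away from the auxiliary benzyl group, which should give (R)-4-benzyl-3-[(R)-2-(3,4,5-trimethoxybenzyl)but-3-enoyl]oxazolidin-2-one F5. Reduction with LiBH4 and MeOH in THF should give (R)-2-(3,4,5-trimethoxybenzyl)but-3-en-1-ol F6 and release the auxiliary. Appel chlorination (PPh3, CCl4, CH2Cl2) then gives 4.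

Step 2. Self-metathesis of the styrene and slow turnover at the allylically branched alkene may limit conversion, and ruthenium hydride-mediated alkene migration would erode the allylic stereocentre. The fallback sets out from 4 and comes back to the route at 6 by a Heck arylation with 4-iodo-1,2-dimethoxybenzene (Pd(OAc)2, P(o-tol)3, Et3N, MeCN, 80 °C). β-Hydride elimination toward the aryl group should give the conjugated E-styrene without any new intermediate.

Further compounds
F1 | step 3 | (R)-4-chloro-3-(3,4,5-trimethoxybenzyl)butan-1-ol | OCC[C@H](CCl)Cc1cc(OC)c(OC)c(OC)c1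
F2 | step 3 | (R)-4-chloro-3-(3,4,5-trimethoxybenzyl)butanoic acid | OC(=O)C[C@H](CCl)Cc1cc(OC)c(OC)c(OC)c1
F3 | step 3 | (R)-4-(3,4,5-trimethoxybenzyl)dihydrofuran-2(3H)-one | O=C1C[C@@H](Cc2cc(OC)c(OC)c(OC)c2)CO1
F4 | step 1 | (R)-4-benzyl-3-(but-3-enoyl)oxazolidin-2-one | C=CCC(=O)N1C(=O)OC[C@H]1Cc1ccccc1
F5 | step 1 | (R)-4-benzyl-3-[(R)-2-(3,4,5-trimethoxybenzyl)but-3-enoyl]oxazolidin-2-one | O=C([C@@H](C=C)Cc1cc(OC)c(OC)c(OC)c1)N1C(=O)OC[C@H]1Cc1ccccc1
F6 | step 1 | (R)-2-(3,4,5-trimethoxybenzyl)but-3-en-1-ol | OC[C@@H](C=C)Cc1cc(OC)c(OC)c(OC)c1
F0 | step 2 | none | none
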